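The constants used here were chosen freely; the result is computed.

Start from a one-step world, in which a substrate decays by first order and the share surviving is the exponential of minus the rate constant times the time; this flask keeps such a step, the uncatalysed path to side product, and sets the catalyst's steps beside it.

    substrate + free catalyst → free catalyst + target (k1 = 3.8 M⁻¹ h⁻¹, Ea1 = 56.0 kJ mol⁻¹)
    substrate → side product (k2 = 9.6 × 10⁻⁴ h⁻¹, Ea2 = 106 kJ mol⁻¹)
    2 free catalyst → spent catalyst A (k3 = 24 M⁻¹ h⁻¹, Ea3 = 44.0 kJ mol⁻¹)
    substrate + free catalyst → spent catalyst B (k4 = 0.38 M⁻¹ h⁻¹, Ea4 = 58.0 kJ mol⁻¹)
    (constants at 0 °C)

| flask | substrate | free catalyst | temperature | time |
|---|---|---|---|---|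
| winter | 0.10 M | 5.0 mM | 0 °C | 50 h |
| summer | 0.10 M | 5.0 mM | 10 °C | 50 h |
| spring | 0.10 M | 5.0 mM | 20 °C | 50 h |

- for a step with 2 of a species take k times the square, and two of it per event
- the constants hold at 0 °C; other temperatures follow from the activation energies

- which of these there is most of at the end, counted by the substrate in it, winter (target / substrate / side product)
- which of these there is most of at the end, counted by the substrate in it, summer (target / substrate / side product)
- which of these there is most of at the end, counted by the substrate in it, spring (target / substrate / side product)
- the largest of these amounts at the end, in percent of the substrate charged, winter
- the largest of these amounts at the end, in percent of the substrate charged, summer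
- the largest of these amounts at the end, in percent of the substrate charged, spring

Every loss of substrate is first order in substrate, so you can write what is left as two factors multiplied, one from the side step and one from the catalyst's steps. For the first factor I take the side clock, the side step's rate constant at the flask's temperature times the time (a Damköhler number), which in spring comes to 1.16. Set out by flask, with the clock, its power of ten and the share it spares, my reckoning reads:

- winter: 0.0480, −1.32, 95.3 %
- summer: 0.250, −0.602, 77.9 %
- spring: 1.16, 0.0645, 31.4 %

Read down the powers of ten, and the clock climbs by 0.717 from winter to summer and by 0.667 from summer to spring. So the summer clock is less than one. The spring clock is more than one. Read the last column, and by this reckoning the side step spares 95.3 % of the charge in winter, 77.9 % in summer and 31.4 % in spring.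

The catalyst's factor lowers each share further. The first half-life of free catalyst by self-deactivation is 4.17 h in winter, shorter than the 36 h half-life of substrate by the catalytic step at the winter charge, so I expect a modest bite and leave it unnumbered. My reckoning stops there: substrate leads in winter and summer, side product in spring.

The forecast says substrate at 81 % in winter, substrate at 63.5 % in summer and side product at 55 % in spring, on these grounds: “The uncatalysed side reaction has by far the highest activation energy and keeps running after the catalyst is gone”.

The flasks give substrate at 80.7 % in winter, substrate at 63.5 % in summer and side product at 56.0 % in spring, as forecast within its margin.

At 17.5 h in spring the side step uses substrate 19 times as fast as the catalytic step. Dividing the 25 % of substrate left in spring by the clock's 31.4 % reads the catalyst's factor as 78.9 %.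

Now read the spring flask at 20 h, where target stands at 17.0 %, close to the 17.4 % at the end, so I keep that factor. The clock is 0.464, and it spares 62.9 %, which the factor brings to 49.6 %. The computed flask holds 50.1 % of substrate against 31.0 % of side product.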